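The zeta run, with 1 equiv of scavenger, had 3.2% of its substrate left at 5.00 d, and the theta run, with 2.5 equiv, had 1.0%. These two readings differ by 2.2 percentage points, and each carries a scatter of 1 point, so the pair shows no clear effect of the scavenger on the substrate left.

in all of them: substrate 0.034 M; free catalyst 0.5 mol%

| charge | reagent | scavenger | remark | time |
|---|---|---|---|---|
| zeta | 1 equiv | 1 equiv (fed, over 4.0 d) | run made earlier; the fed solution adds 0.20 times the starting volume |  |
| eta | 1 equiv | 1.7 equiv (fed, over 4.0 d) | run made earlier; the fed solution adds 0.20 times the starting volume |  |
| theta | 1 equiv | 2.5 equiv (fed, over 4.0 d) | run made earlier; the fed solution adds 0.20 times the starting volume |  |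
| Friday's | 1.00 equiv | 1.60 equiv (fed, over 4.0 d) | the fed solution adds 0.20 times the starting volume | 10 d |
| Saturday's | 1.00 equiv | 3.20 equiv (fed, over 4.0 d) | the fed solution adds 0.20 times the starting volume | 10 d |
| Monday's | 1.00 equiv | 0.800 equiv (fed, over 4.0 d) | the fed solution adds 0.20 times the starting volume | 10 d |

| run | time / d | substrate / % | target / % |
|---|---|---|---|
| zeta | 1.25 | 40.0 | 57.3 |
| zeta | 2.50 | 17.2 | 84.1 |
| zeta | 4.00 | 5.5 | 92.8 |
| zeta | 5.00 | 3.2 | 97.6 |
| eta | 0.417 | 75.9 | 25.4 |
| eta | 0.833 | 56.0 | 44.4 |
| eta | 2.00 | 24.7 | 74.8 |
| eta | 5.00 | 1.6 | 98.1 |
| theta | 0.625 | 65.7 | 34.8 |
| theta | 1.67 | 30.8 | 69.9 |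
| theta | 3.00 | 10.6 | 89.4 |
| theta | 5.00 | 1.0 | 98.0 |

(standard deviation of a reading: 1 percentage point)

- amounts and yields of released group count idle adduct too
- charges are per starting volume, the dose included; the dosed solution carries all of it
- the analysis behind the earlier runs scatters by 1 percentage point, standard deviation
- steps under discussion: reagent + catalyst intermediate A -> catalyst intermediate B; 2 free catalyst <-> resting dimer; scavenger + released group -> scavenged by-product; substrate + free catalyst <-> catalyst intermediate A; reagent + released group <-> idle adduct; catalyst intermediate D -> free catalyst + target; catalyst intermediate C -> catalyst intermediate D; catalyst intermediate B -> released group + catalyst intermediate C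

1. part of the substrate that has reacted at the end, Friday's
2. part of the substrate that has reacted at the end, Saturday's
3. part of the substrate that has reacted at the end, Monday's
4. what raising the equivalents of scavenger from its lowest to its highest value here does to the part of the substrate that has reacted (changes below 5 percentage points count as none) (no change / it rises / it falls)

Each catalytic turn takes up one reagent and returns one target. The reagent ceiling, the charge of reagent over the charge of substrate, is therefore the largest part of the substrate that can become target: 100% in the three new flasks, whatever the scavenger.

The eta readings give an apparent first-order constant of 0.842 /d, so 10 d is long against its time. Going round once more, substrate and reagent were charged equally and fall together, so the tail may run slower than this constant. The reckoning here still puts the three flasks just under the ceiling, with no change across the scavenger range.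

The forecast gave 99.9%, 100% and 97% with no change. For Monday's flask, where scavenger stands below reagent, it judged that “binding looks weak”.

The simulation gives 99.6%, 99.6% and 99.6%, no change, with a change of 0.034 points.

    reagent + catalyst intermediate A → catalyst intermediate B (k = 57.0 /M/min)
    2 free catalyst ⇌ resting dimer, settled at all times (K = 3.50 × 10⁵ /M)
    scavenger + released group → scavenged by-product (k = 0.170 /M/min)
    substrate + free catalyst ⇌ catalyst intermediate A (K = 2700 /M, k = 43.0 /M/min)
    reagent + released group ⇌ idle adduct, settled at all times (K = 20.0 /M)
    catalyst intermediate D → free catalyst + target (k = 4.30 /min)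
    catalyst intermediate C → catalyst intermediate D (k = 0.750 /min)
    catalyst intermediate B → released group + catalyst intermediate C (k = 0.350 /min)

A neighbouring flask is Saturday's with 0.600 equiv of reagent, the other charges as before. Its ceiling is 60.0%, and the flask holds 60.0% of target at 10.0 d. Reagent is the limiting reagent there, with 0% of its charge left at 10.0 d, while 40% of the substrate and 81% of the scavenger remain.

(The numbers in the tables come from a simulation with constants of no real substance; noise was put on by code.)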